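**Retrosynthetic overview**
- The strategy rests on one feature of ring A. C8 carries the aryloxy oxygen and C8a carries the lactone carbonyl C1, and the two carbons are neighbours. Cutting C8–O and C8a–C1 together leads back to an aryne, the phenoxide of ring B and CO2.
- A chlorine on the future C4a steers this double addition. It is later exchanged for the C4–C3–pentyl unit by Sonogashira coupling with 1-heptyne.
- Rings A and B are bought as benzene rings (4-(benzyloxy)phenol and olivetol). The only ring formed is the pyranone ring C, closed late at O2–C3 by a 6-endo-dig cyclisation, and the two benzyl groups are then removed.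
- The silylaryl triflate is made by two ortho-halogenations, O-silylation and retro-Brook/triflation. The ring B phenol is made by formylation, methylation, benzylation and Baeyer–Villiger oxidation.

Key step: step 9

Remark: isocoumarin numbering is used throughout (C1 carbonyl, O2, C3 pentyl, C4, C4a, C5–C8, C8a). The target has no stereocentre, so no step has to control configuration.

**Step 1**
Reactants: 1 4-(benzyloxy)phenol
Product: 2 4-(benzyloxy)-2-chlorophenol
Conditions: SO2Cl2 (1.0 equiv), i-Pr2NH (cat.), toluene, 0 °C to rt
Reagents that add atoms: sulfuryl chloride, O=S(=O)(Cl)Cl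
Why: Amine-catalysed electrophilic ortho-chlorination of a phenol, in which the free hydroxyl is the strongest director, its para position is blocked, and one equivalent of reagent should stop at the monochloride.

**Step 2**
Reactants: 2 4-(benzyloxy)-2-chlorophenol
Product: 3 4-(benzyloxy)-2-bromo-6-chlorophenol
Conditions: NBS (1.0 equiv), i-Pr2NH (cat.), CH2Cl2, 0 °C, dark
Reagents that add atoms: N-bromosuccinimide, O=C1CCC(=O)N1Br
Why: Ortho-bromination of a phenol with NBS, in which the one remaining carbon ortho to the hydroxyl is the most activated site and the benzyl ring is far less electron-rich.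

**Step 3**
Reactants: 3 4-(benzyloxy)-2-bromo-6-chlorophenol
Product: 4 [4-(benzyloxy)-2-bromo-6-chlorophenoxy]trimethylsilane
Conditions: HMDS, THF, reflux; concentrate, use crude
Reagents that add atoms: hexamethyldisilazane, C[Si](C)(C)N[Si](C)(C)C
Why: O-silylation of the phenol with HMDS gives only ammonia beside the silyl ether, so the dry crude product can go straight into the lithiation.

**Step 4**
Reactants: 4 [4-(benzyloxy)-2-bromo-6-chlorophenoxy]trimethylsilane
Product: 7 4-(benzyloxy)-2-chloro-6-(trimethylsilyl)phenyl trifluoromethanesulfonate, via aryllithium 5 (not isolated), via lithium phenoxide 6 (not isolated)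
Conditions: n-BuLi (1.1 equiv), THF, −78 °C; then Tf2O (1.2 equiv), −78 °C; aq NaHCO3
Reagents that add atoms: trifluoromethanesulfonic anhydride, O=S(=O)(OS(=O)(=O)C(F)(F)F)C(F)(F)F
Why: Bromine–lithium exchange outruns attack on C–Cl or on the benzylic CH2 at −78 °C, aryllithium 5 undergoes the retro-Brook 1,3-shift of silicon from O to C, and phenoxide 6 is triflated in the same flask, which is the standard one-pot route to ortho-silylaryl triflates.

**Step 5**
Reactants: 8 olivetol (5-pentylbenzene-1,3-diol)
Product: 10 2,4-dihydroxy-6-pentylbenzaldehyde, via iminium chloride 9 (not isolated)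
Conditions: POCl3 (1.2 equiv), DMF, 0 °C to rt; then ice/H2O
Reagents that add atoms: N,N-dimethylformamide, CN(C)C=O; water, O
Why: Vilsmeier–Haack formylation, which on 5-alkylresorcinols takes place para to one hydroxyl and ortho to the other, next to the alkyl chain, after which water hydrolyses iminium 9 and supplies the aldehyde oxygen.

**Step 6**
Reactants: 10 2,4-dihydroxy-6-pentylbenzaldehyde
Product: 11 2-hydroxy-4-methoxy-6-pentylbenzaldehyde
Conditions: MeI (1.05 equiv), K2CO3 (1.1 equiv), acetone, rt
Reagents that add atoms: iodomethane, CI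
Why: Williamson etherification that is selective because the C2 hydroxyl is held in a hydrogen bond to the aldehyde, so the free and more acidic C4 hydroxyl para to the formyl group is alkylated.

**Step 7**
Reactants: 11 2-hydroxy-4-methoxy-6-pentylbenzaldehyde
Product: 12 2-(benzyloxy)-4-methoxy-6-pentylbenzaldehyde
Conditions: BnBr, K2CO3, DMF, 60 °C
Reagents that add atoms: benzyl bromide, BrCc1ccccc1
Why: Williamson etherification of the only remaining phenol, for which a polar solvent and heating overcome the hydrogen bond to the aldehyde.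

**Step 8**
Reactants: 12 2-(benzyloxy)-4-methoxy-6-pentylbenzaldehyde
Product: 14 2-(benzyloxy)-4-methoxy-6-pentylphenol, via aryl formate 13 (not isolated)
Conditions: mCPBA, CH2Cl2, 0 °C to rt; wash with aq Na2S2O3/NaHCO3; then K2CO3 (cat.), MeOH, rt
Reagents that add atoms: 3-chloroperoxybenzoic acid, OOC(=O)c1cccc(Cl)c1
Why: Baeyer–Villiger (Dakin-type) oxidation in which the electron-rich aryl group migrates in preference to hydride, and formate 13 is methanolysed only after the peracid is washed out, so the oxidisable free phenol never meets the oxidant.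

**Step 9**
Reactants: 14 2-(benzyloxy)-4-methoxy-6-pentylphenol (1.2 equiv); 7 4-(benzyloxy)-2-chloro-6-(trimethylsilyl)phenyl trifluoromethanesulfonate (1.0 equiv); 15 carbon dioxide
Product: 19 4-(benzyloxy)-2-[2-(benzyloxy)-4-methoxy-6-pentylphenoxy]-6-chlorobenzoic acid, via potassium phenoxide 16 (not isolated), via aryne 17 (not isolated), via aryl anion 18 (not isolated)
Conditions: 14, KH (1.05 equiv per 14), THF, 0 °C; then 18-crown-6, spray-dried KF (3 equiv), dry CO2 (1 atm, saturated solution); 7 in THF by syringe pump, 0 °C; aq HCl, acid–base extraction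
Reagents that add atoms: none
Why: Proposed new method: fluoride attacks the silicon of 7 and triflate leaves, which releases aryne 17; the oxygen of phenoxide 16 adds to the aryne carbon that becomes C8, and the aryl anion 18 thus placed on C8a adds to dissolved CO2, so that the C8–O and C8a–C1 bonds form in one flask (no ring closes and no stereocentre arises). The closest known reaction types are the three-component coupling of arynes, secondary amines and CO2 to anthranilic acids under KF/18-crown-6 in THF and the O-arylation of phenols by arynes; new here is the union of an anionic oxygen nucleophile with carboxylative capture of the aryl anion. Regioselectivity is needed and is secured by the chlorine on the future C4a: its inductive pull distorts the triple bond so that the remote carbon is the more electrophilic one, the developing charge sits next to the C–Cl bond, and the bulky nucleophile avoids the flank next to chlorine, while the benzyloxy group at the future C6 exerts only a weak opposing bias. The two ortho substituents of 16, which hamper copper- or palladium-mediated etherification, matter little because the attack goes to an unhindered sp carbon in the ring plane. Chemoselectivity rests on the medium: the phenoxide is preformed with KH so that only H2 leaves, acetonitrile and other C–H or O–H acids are excluded, the THF is saturated with CO2 and 7 is added slowly at 0 °C, so that carboxylation of 18 should outrun protonation and loss of chloride. The slight excess of 16 keeps the hindered product carboxylate from competing for the aryne, and the acid is parted from neutral by-products by extraction into base.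

**Step 10**
Reactants: 19 4-(benzyloxy)-2-[2-(benzyloxy)-4-methoxy-6-pentylphenoxy]-6-chlorobenzoic acid
Product: 20 methyl 4-(benzyloxy)-2-[2-(benzyloxy)-4-methoxy-6-pentylphenoxy]-6-chlorobenzoate
Conditions: MeI, K2CO3, DMF, rt
Reagents that add atoms: iodomethane, CI
Why: SN2 alkylation of the carboxylate avoids any tetrahedral intermediate at the doubly ortho-substituted carbonyl, where Fischer esterification would stall.

**Step 11**
Reactants: 20 methyl 4-(benzyloxy)-2-[2-(benzyloxy)-4-methoxy-6-pentylphenoxy]-6-chlorobenzoate; 21 1-heptyne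
Product: 22 methyl 4-(benzyloxy)-2-[2-(benzyloxy)-4-methoxy-6-pentylphenoxy]-6-(hept-1-yn-1-yl)benzoate
Conditions: PdCl2(MeCN)2 (3 mol %), XPhos (9 mol %), Cs2CO3, MeCN, 85 °C, sealed tube
Reagents that add atoms: none
Why: Copper-free Sonogashira coupling of an aryl chloride, in which the bulky electron-rich biaryl phosphine lets zerovalent palladium insert into the C–Cl bond, itself activated by the ortho ester, and leaving out copper avoids alkyne homocoupling.

**Step 12**
Reactants: 22 methyl 4-(benzyloxy)-2-[2-(benzyloxy)-4-methoxy-6-pentylphenoxy]-6-(hept-1-yn-1-yl)benzoate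
Product: 23 6-(benzyloxy)-8-[2-(benzyloxy)-4-methoxy-6-pentylphenoxy]-3-pentyl-1H-isochromen-1-one
Conditions: AuCl3 (10 mol %), H2O (2 equiv), MeCN, 50 °C
Reagents that add atoms: water, O
Why: π-Acid-catalysed 6-endo-dig cyclisation of a methyl 2-alkynylbenzoate, in which the ester carbonyl oxygen attacks the gold-activated alkyne carbon bearing the pentyl chain (O2–C3), the 1-methoxyisochromenylium ion takes up water at C1 and expels methanol, and protodeauration leaves C4–H.

**Step 13**
Reactants: 23 6-(benzyloxy)-8-[2-(benzyloxy)-4-methoxy-6-pentylphenoxy]-3-pentyl-1H-isochromen-1-one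
Product: 24 6-hydroxy-8-(2-hydroxy-4-methoxy-6-pentylphenoxy)-3-pentyl-1H-isochromen-1-one (CNP0409817.0)
Conditions: BCl3 (5 equiv), pentamethylbenzene (6 equiv), CH2Cl2, −78 °C; quench with H2O
Reagents that add atoms: none
Why: Lewis-acid debenzylation with a cation scavenger, in which both aryl benzyl ethers ionise at −78 °C while the unchelated aryl methyl ether, the diaryl ether and the enol lactone stay intact, and pentamethylbenzene takes up the benzyl cations before they can alkylate rings A or B.

**Compound list**
1 | 4-(benzyloxy)phenol | Oc1ccc(OCc2ccccc2)cc1 | starting material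
2 | 4-(benzyloxy)-2-chlorophenol | Oc1ccc(OCc2ccccc2)cc1Cl | intermediate
3 | 4-(benzyloxy)-2-bromo-6-chlorophenol | Oc1c(Br)cc(OCc2ccccc2)cc1Cl | intermediate
4 | [4-(benzyloxy)-2-bromo-6-chlorophenoxy]trimethylsilane | C[Si](C)(C)Oc1c(Br)cc(OCc2ccccc2)cc1Cl | intermediate
5 | [5-(benzyloxy)-3-chloro-2-(trimethylsilyloxy)phenyl]lithium (not isolated) | [Li]c1cc(OCc2ccccc2)cc(Cl)c1O[Si](C)(C)C | intermediate
6 | lithium 4-(benzyloxy)-2-chloro-6-(trimethylsilyl)phenoxide (not isolated) | [Li+].[O-]c1c(Cl)cc(OCc2ccccc2)cc1[Si](C)(C)C | intermediate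
7 | 4-(benzyloxy)-2-chloro-6-(trimethylsilyl)phenyl trifluoromethanesulfonate | C[Si](C)(C)c1cc(OCc2ccccc2)cc(Cl)c1OS(=O)(=O)C(F)(F)F | intermediate
8 | olivetol | CCCCCc1cc(O)cc(O)c1 | starting material
9 | (2,4-dihydroxy-6-pentylbenzylidene)dimethylammonium chloride (not isolated) | CCCCCc1cc(O)cc(O)c1C=[N+](C)C.[Cl-] | intermediate
10 | 2,4-dihydroxy-6-pentylbenzaldehyde | CCCCCc1cc(O)cc(O)c1C=O | intermediate
11 | 2-hydroxy-4-methoxy-6-pentylbenzaldehyde | CCCCCc1cc(OC)cc(O)c1C=O | intermediate
12 | 2-(benzyloxy)-4-methoxy-6-pentylbenzaldehyde | CCCCCc1cc(OC)cc(OCc2ccccc2)c1C=O | intermediate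
13 | 2-(benzyloxy)-4-methoxy-6-pentylphenyl formate (not isolated) | CCCCCc1cc(OC)cc(OCc2ccccc2)c1OC=O | intermediate
14 | 2-(benzyloxy)-4-methoxy-6-pentylphenol | CCCCCc1cc(OC)cc(OCc2ccccc2)c1O | intermediate
15 | carbon dioxide | O=C=O | starting material
16 | potassium 2-(benzyloxy)-4-methoxy-6-pentylphenoxide (not isolated) | CCCCCc1cc(OC)cc(OCc2ccccc2)c1[O-].[K+] | intermediate
17 | 5-(benzyloxy)-3-chlorobenzyne (not isolated) | ClC1=CC(OCc2ccccc2)=CC#C1 | intermediate
18 | potassium 4-(benzyloxy)-2-[2-(benzyloxy)-4-methoxy-6-pentylphenoxy]-6-chlorophenyl anion (not isolated) | CCCCCc1cc(OC)cc(OCc2ccccc2)c1Oc1cc(OCc2ccccc2)cc(Cl)[c-]1.[K+] | intermediate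
19 | 4-(benzyloxy)-2-[2-(benzyloxy)-4-methoxy-6-pentylphenoxy]-6-chlorobenzoic acid | CCCCCc1cc(OC)cc(OCc2ccccc2)c1Oc1cc(OCc2ccccc2)cc(Cl)c1C(=O)O | intermediate
20 | methyl 4-(benzyloxy)-2-[2-(benzyloxy)-4-methoxy-6-pentylphenoxy]-6-chlorobenzoate | CCCCCc1cc(OC)cc(OCc2ccccc2)c1Oc1cc(OCc2ccccc2)cc(Cl)c1C(=O)OC | intermediate
21 | 1-heptyne | CCCCCC#C | starting material
22 | methyl 4-(benzyloxy)-2-[2-(benzyloxy)-4-methoxy-6-pentylphenoxy]-6-(hept-1-yn-1-yl)benzoate | CCCCCC#Cc1cc(OCc2ccccc2)cc(Oc2c(CCCCC)cc(OC)cc2OCc2ccccc2)c1C(=O)OC | intermediate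
23 | 6-(benzyloxy)-8-[2-(benzyloxy)-4-methoxy-6-pentylphenoxy]-3-pentyl-1H-isochromen-1-one | CCCCCc1cc2cc(OCc3ccccc3)cc(Oc3c(OCc4ccccc4)cc(OC)cc3CCCCC)c2c(=O)o1 | intermediate
24 | 6-hydroxy-8-(2-hydroxy-4-methoxy-6-pentylphenoxy)-3-pentyl-1H-isochromen-1-one | CCCCCc1cc2cc(O)cc(Oc3c(O)cc(OC)cc3CCCCC)c2c(=O)o1 | target

**Step count**
- Total step count: 13.
- Longest linear sequence: 9 steps (steps 1–4 or steps 5–8, followed by steps 9–13).

**Steps most likely to fail**

1. **Step 9.**
   - What may go wrong: the aryl anion may be protonated before it meets CO2. It may expel chloride and open a second aryne. The phenoxide–CO2 adduct may add through its carbonate oxygen and then transfer the acyl group. The product carboxylate may be arylated by further aryne.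
   - Fallback (known chemistry, sets out from 14 and returns at 19): purchased 3-chloro-5-fluorophenol is benzylated (BnBr, K2CO3, DMF) to 1-(benzyloxy)-3-chloro-5-fluorobenzene F1. This is deprotonated by LDA in THF at −78 °C at the carbon between fluorine and chlorine (directed ortho-metalation) and formylated with DMF to 4-(benzyloxy)-2-chloro-6-fluorobenzaldehyde F2. Nucleophilic aromatic substitution of the aldehyde-activated fluoride by 14 (K2CO3, DMF, 110 °C) gives 4-(benzyloxy)-2-[2-(benzyloxy)-4-methoxy-6-pentylphenoxy]-6-chlorobenzaldehyde F3. Pinnick oxidation (NaClO2, NaH2PO4, 2-methyl-2-butene, t-BuOH/H2O) then gives 19.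

2. **Step 11.**
   - What may go wrong: oxidative addition into the chloride next to the twisted ester may be sluggish, so that alkyne oligomerisation and catalyst decay take over.
   - Fallback (sets out from 19 and returns at 23; steps 10–12 drop out): Claisen condensation of 2-heptanone with ethyl hexanoate (NaH, THF) gives trideca-6,8-dione F4. Heating 19 with F4, CuI (monovalent copper) and K3PO4 in DMF at 110–120 °C brings about Hurtley-type C-arylation at the carboxylate-activated C–Cl bond. Retro-Claisen loss of hexanoate and enol lactonisation follow in the same flask and give 23.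

3. **Step 12.**
   - What may go wrong: 5-exo-dig closure to the alkylidene phthalide may compete. The alkyne may simply be hydrated without ring closure. The electron-rich ring B may reduce gold trichloride and so kill the catalyst.
   - Fallback (sets out from 22 and returns at 23): iodocyclisation with I2 in CH2Cl2 at rt is an electrophilic 6-endo-dig closure in which iodide takes off the ester methyl group. It gives 6-(benzyloxy)-8-[2-(benzyloxy)-4-methoxy-6-pentylphenoxy]-4-iodo-3-pentyl-1H-isochromen-1-one F5. Hydrodeiodination with Pd(PPh3)4 and HCO2Na in DMF at 80 °C gives 23 without touching the benzyl ethers.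

**Further compounds**
F1 | step 9 | 1-(benzyloxy)-3-chloro-5-fluorobenzene | Fc1cc(Cl)cc(OCc2ccccc2)c1
F2 | step 9 | 4-(benzyloxy)-2-chloro-6-fluorobenzaldehyde | O=Cc1c(F)cc(OCc2ccccc2)cc1Cl
F3 | step 9 | 4-(benzyloxy)-2-[2-(benzyloxy)-4-methoxy-6-pentylphenoxy]-6-chlorobenzaldehyde | CCCCCc1cc(OC)cc(OCc2ccccc2)c1Oc1cc(OCc2ccccc2)cc(Cl)c1C=O
F4 | step 11 | trideca-6,8-dione | CCCCCC(=O)CC(=O)CCCCC
F5 | step 12 | 6-(benzyloxy)-8-[2-(benzyloxy)-4-methoxy-6-pentylphenoxy]-4-iodo-3-pentyl-1H-isochromen-1-one | CCCCCc1oc(=O)c2c(Oc3c(OCc4ccccc4)cc(OC)cc3CCCCC)cc(OCc3ccccc3)cc2c1I
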